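**Strategy.** The pyran ring is disconnected at O1–C8a, C4–C4a and O1–C2, so that O1, C2, C3 and C4 all come from prenal and ring A comes from an aryne. The plan exploits the fact that the C4a–C8a bond of ring A lies directly beside the oxygen-bearing C5: it is the strained bond of a 3-oxygenated aryne, polarised for oxygen attack at C8a. In one operation fluoride unmasks the aryne, prenal inserts through its carbonyl group, and the resulting ortho-quinone methide closes by oxa-6π electrocyclisation to the 2,2-dimethylchromene. The precursor is a pentasubstituted ring A: C8a triflate, C4a trimethylsilyl, C5 diethylcarbamate, C6 prenyl and the C7 arylethyl chain, with its phenol as a methoxymethyl ether.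

Key step: step 10

Remark: atom labels (O1, C2 … C8a, ring A; ring B and 4' for the para-oxygenated phenyl ring) follow 2H-chromene numbering of the target and are also used for the corresponding atoms of earlier intermediates.

Remark: the three phenols of hydrogenated resveratrol cannot be told apart reliably, so the bibenzyl is assembled from two arenes with the 4' oxygen already protected.

Remark: the phenol that becomes the triflate must be masked during the two lithiations; a tetrahydropyranyl acetal is used (one uncontrolled acetal stereocentre in 11–17, racemic, removed in step 8).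

Step 1
Reactants: 1 3,5-bis(benzyloxy)benzyl bromide; 2 triethyl phosphite
Product: 3 diethyl [3,5-bis(benzyloxy)benzyl]phosphonate
Conditions: P(OEt)3 (neat, excess), 130 °C, EtBr distilled off
Reagents that add atoms: triethyl phosphite (2), CCOP(OCC)OCC
Why: Michaelis–Arbuzov reaction of a primary benzylic bromide, in which phosphorus displaces bromide and the released bromide dealkylates the phosphonium ion.

Step 2
Reactants: 3 diethyl [3,5-bis(benzyloxy)benzyl]phosphonate; 4 4-(methoxymethoxy)benzaldehyde
Product: 6 (E)-1,3-bis(benzyloxy)-5-[2-[4-(methoxymethoxy)phenyl]ethenyl]benzene, via sodium phosphonate carbanion 5 (not isolated)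
Conditions: NaH, THF, 0 °C; then 4, 0 °C → rt
Reagents that add atoms: 4-(methoxymethoxy)benzaldehyde (4), COCOc1ccc(C=O)cc1
Why: Horner–Wadsworth–Emmons olefination of an aryl aldehyde with a benzylphosphonate anion should give the E-stilbene, whose geometry is erased in step 3.

Step 3
Reactants: 6 (E)-1,3-bis(benzyloxy)-5-[2-[4-(methoxymethoxy)phenyl]ethenyl]benzene
Product: 8 5-[2-[4-(methoxymethoxy)phenyl]ethyl]benzene-1,3-diol, via saturated bis(benzyl ether) 7 (not isolated)
Conditions: H2 (1 atm), 10% Pd/C, EtOAc–MeOH, rt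
Reagents that add atoms: none
Why: heterogeneous catalytic hydrogenation saturates the stilbene and hydrogenolyses both benzyl ethers under neutral conditions that leave the methoxymethyl acetal untouched.

Step 4
Reactants: 8 5-[2-[4-(methoxymethoxy)phenyl]ethyl]benzene-1,3-diol; 9 N,N-diethylcarbamoyl chloride
Product: 10 3-hydroxy-5-[2-[4-(methoxymethoxy)phenyl]ethyl]phenyl N,N-diethylcarbamate
Conditions: Et2NCOCl (slightly less than 1 equiv, slow addition), K2CO3, MeCN, 60 °C
Reagents that add atoms: N,N-diethylcarbamoyl chloride (9), CCN(CC)C(=O)Cl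
Why: O-carbamoylation of a phenol; since the two hydroxyls of 8 are equivalent, limiting the chloride should favour the mono-carbamate, which is separable from the bis-carbamate and from recovered 8 (recycled).

Step 5
Reactants: 10 3-hydroxy-5-[2-[4-(methoxymethoxy)phenyl]ethyl]phenyl N,N-diethylcarbamate
Product: 11 3-[2-[4-(methoxymethoxy)phenyl]ethyl]-5-(tetrahydro-2H-pyran-2-yloxy)phenyl N,N-diethylcarbamate (racemic)
Conditions: 3,4-dihydro-2H-pyran, PPTS (cat.), CH2Cl2, rt
Reagents that add atoms: 3,4-dihydro-2H-pyran, C1=COCCC1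
Why: acid-catalysed addition of the phenol to the enol ether (tetrahydropyranylation) masks the acidic OH and adds a second, weaker directing oxygen; the new acetal stereocentre forms as a racemate and is removed in step 8.

Step 6
Reactants: 11 3-[2-[4-(methoxymethoxy)phenyl]ethyl]-5-(tetrahydro-2H-pyran-2-yloxy)phenyl N,N-diethylcarbamate
Product: 13 5-[2-[4-(methoxymethoxy)phenyl]ethyl]-3-(tetrahydro-2H-pyran-2-yloxy)-2-(trimethylsilyl)phenyl N,N-diethylcarbamate, via aryllithium 12 (not isolated)
Conditions: s-BuLi, TMEDA, THF, −78 °C; TMSCl, −78 °C → rt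
Reagents that add atoms: chlorotrimethylsilane, C[Si](C)(C)Cl
Why: directed ortho-metalation; the carbon between the carbamate and the acetal oxygen (future C4a) is activated by both directing groups and should be lithiated before any other aryl C–H, and silylation at −78 °C precedes any anionic ortho-Fries shift.

Step 7
Reactants: 13 5-[2-[4-(methoxymethoxy)phenyl]ethyl]-3-(tetrahydro-2H-pyran-2-yloxy)-2-(trimethylsilyl)phenyl N,N-diethylcarbamate; 14 prenyl bromide (1-bromo-3-methylbut-2-ene)
Product: 17 3-[2-[4-(methoxymethoxy)phenyl]ethyl]-2-(3-methylbut-2-en-1-yl)-5-(tetrahydro-2H-pyran-2-yloxy)-6-(trimethylsilyl)phenyl N,N-diethylcarbamate, via aryllithium 15 (not isolated), via arylcopper 16 (not isolated)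
Conditions: s-BuLi, TMEDA, THF, −78 °C; CuBr·SMe2, −78 → −40 °C; prenyl bromide, −78 → 0 °C
Reagents that add atoms: prenyl bromide (14), CC(C)=CCBr
Why: a second directed ortho-metalation goes to the only remaining carbamate-ortho carbon (future C6) because silicon blocks the other and the carbamate outranks both acetal ethers as director; transmetalation to copper stops carbamoyl migration, and the arylcopper should be allylated at the unsubstituted terminus of prenyl bromide.

Step 8
Reactants: 17 3-[2-[4-(methoxymethoxy)phenyl]ethyl]-2-(3-methylbut-2-en-1-yl)-5-(tetrahydro-2H-pyran-2-yloxy)-6-(trimethylsilyl)phenyl N,N-diethylcarbamate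
Product: 18 3-hydroxy-5-[2-[4-(methoxymethoxy)phenyl]ethyl]-6-(3-methylbut-2-en-1-yl)-2-(trimethylsilyl)phenyl N,N-diethylcarbamate
Conditions: PPTS (cat.), MeOH–THF, rt
Reagents that add atoms: none
Why: mild acid-catalysed transacetalisation removes the labile aryl tetrahydropyranyl acetal at an acidity at which the aryl methoxymethyl ether, the aryl–silicon bond and the prenyl group should persist.

Step 9
Reactants: 18 3-hydroxy-5-[2-[4-(methoxymethoxy)phenyl]ethyl]-6-(3-methylbut-2-en-1-yl)-2-(trimethylsilyl)phenyl N,N-diethylcarbamate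
Product: 19 3-[(diethylcarbamoyl)oxy]-5-[2-[4-(methoxymethoxy)phenyl]ethyl]-4-(3-methylbut-2-en-1-yl)-2-(trimethylsilyl)phenyl trifluoromethanesulfonate
Conditions: PhNTf2, DBU, MeCN, rt
Reagents that add atoms: N-phenylbis(trifluoromethanesulfonimide), O=S(=O)(N(c1ccccc1)S(=O)(=O)C(F)(F)F)C(F)(F)F
Why: O-triflylation of the phenoxide with a mild triflyl donor is the standard last step towards ortho-silylaryl triflates, and the fluoride-free basic conditions do not trigger elimination.

Step 10
Reactants: 19 3-[(diethylcarbamoyl)oxy]-5-[2-[4-(methoxymethoxy)phenyl]ethyl]-4-(3-methylbut-2-en-1-yl)-2-(trimethylsilyl)phenyl trifluoromethanesulfonate; 20 prenal (3-methylbut-2-enal)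
Product: 24 2,2-dimethyl-7-[2-[4-(methoxymethoxy)phenyl]ethyl]-6-(3-methylbut-2-en-1-yl)-2H-chromen-5-yl N,N-diethylcarbamate, via aryne 21 (not isolated), via benzoxete 22 (not isolated), via ortho-quinone methide 23 (not isolated)
Conditions: CsF (3 equiv), prenal (5 equiv), MeCN, rt, 19 added slowly
Reagents that add atoms: prenal (20), CC(C)=CC=O
Why: Fluoride attack on silicon in 19 expels triflate to give aryne 21, whose C4a–C8a bond is distorted by the inductively withdrawing C5 carbamate oxygen so that C8a is the more electrophilic terminus. The carbonyl oxygen of prenal therefore bonds to C8a, the developing aryl anion at C4a (stabilised next to the C5 oxygen) collapses onto the carbonyl carbon in a formal [2+2] addition that closes the four-membered ring of benzoxete 22, and thermal 4π ring opening gives the (Z)-ortho-quinone methide 23. Thermal disrotatory oxa-6π electrocyclisation of 23, in which the dienone oxygen bonds to the CMe2 terminus (O1–C2), closes the six-membered pyran ring and restores the aromaticity of ring A. This is the known insertion of arynes into the C=O bond of α,β-unsaturated aldehydes leading to 2H-chromenes, applied here to a 3-oxygenated aryne. No stereocentre persists, because C2 carries two methyl groups and the benzoxete carbon becomes sp2. The step needs a single orientation of addition across the unsymmetrical aryne, secured by the C5 oxygen substituent and the unhindered C8–H flank of C8a, and it needs the aldehyde to outrun intermolecular ene reaction of the aryne with prenyl groups, which excess prenal and slow aryne release should secure.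

Step 11
Reactants: 24 2,2-dimethyl-7-[2-[4-(methoxymethoxy)phenyl]ethyl]-6-(3-methylbut-2-en-1-yl)-2H-chromen-5-yl N,N-diethylcarbamate
Product: 25 7-[2-(4-hydroxyphenyl)ethyl]-2,2-dimethyl-6-(3-methylbut-2-en-1-yl)-2H-chromen-5-yl N,N-diethylcarbamate
Conditions: HCl (0.5 M), MeOH–THF, rt → 40 °C
Reagents that add atoms: none
Why: acid-catalysed methanolysis of the aryl methoxymethyl acetal, run while the C5 oxygen is still a carbamate so that no free phenol sits beside the prenyl group to add across it under acid.

Step 12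
Reactants: 25 7-[2-(4-hydroxyphenyl)ethyl]-2,2-dimethyl-6-(3-methylbut-2-en-1-yl)-2H-chromen-5-yl N,N-diethylcarbamate
Product: 26 7-[2-(4-hydroxyphenyl)ethyl]-2,2-dimethyl-6-(3-methylbut-2-en-1-yl)-2H-chromen-5-ol (target)
Conditions: LiAlH4 (excess), THF, 0 °C → reflux; aqueous Rochelle salt work-up
Reagents that add atoms: none
Why: hydride reduction of the aryl carbamate releases the C5 phenoxide and N,N-diethylmethylamine, the prenyl and chromene double bonds are inert to LiAlH4, and the near-neutral work-up keeps acid away from the ortho-prenyl phenol.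

**Compound list**

1 | 3,5-bis(benzyloxy)benzyl bromide | BrCc1cc(OCc2ccccc2)cc(OCc2ccccc2)c1 | starting material
2 | triethyl phosphite | CCOP(OCC)OCC | starting material
3 | diethyl [3,5-bis(benzyloxy)benzyl]phosphonate | CCOP(=O)(OCC)Cc1cc(OCc2ccccc2)cc(OCc2ccccc2)c1 | intermediate
4 | 4-(methoxymethoxy)benzaldehyde | COCOc1ccc(C=O)cc1 | starting material
5 | sodium salt of the benzylic carbanion of 3 (not isolated) | CCOP(=O)(OCC)[CH-]c1cc(OCc2ccccc2)cc(OCc2ccccc2)c1.[Na+] | intermediate
6 | (E)-1,3-bis(benzyloxy)-5-[2-[4-(methoxymethoxy)phenyl]ethenyl]benzene | COCOc1ccc(/C=C/c2cc(OCc3ccccc3)cc(OCc3ccccc3)c2)cc1 | intermediate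
7 | 1,3-bis(benzyloxy)-5-[2-[4-(methoxymethoxy)phenyl]ethyl]benzene (not isolated) | COCOc1ccc(CCc2cc(OCc3ccccc3)cc(OCc3ccccc3)c2)cc1 | intermediate
8 | 5-[2-[4-(methoxymethoxy)phenyl]ethyl]benzene-1,3-diol | COCOc1ccc(CCc2cc(O)cc(O)c2)cc1 | intermediate
9 | N,N-diethylcarbamoyl chloride | CCN(CC)C(=O)Cl | starting material
10 | 3-hydroxy-5-[2-[4-(methoxymethoxy)phenyl]ethyl]phenyl N,N-diethylcarbamate | CCN(CC)C(=O)Oc1cc(O)cc(CCc2ccc(OCOC)cc2)c1 | intermediate
11 | 3-[2-[4-(methoxymethoxy)phenyl]ethyl]-5-(tetrahydro-2H-pyran-2-yloxy)phenyl N,N-diethylcarbamate, racemic at the acetal carbon | CCN(CC)C(=O)Oc1cc(OC2CCCCO2)cc(CCc2ccc(OCOC)cc2)c1 | intermediate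
12 | 2-lithio derivative of 11, lithium on the carbon between the two ring A oxygens (not isolated) | CCN(CC)C(=O)Oc1c([Li])c(OC2CCCCO2)cc(CCc2ccc(OCOC)cc2)c1 | intermediate
13 | 5-[2-[4-(methoxymethoxy)phenyl]ethyl]-3-(tetrahydro-2H-pyran-2-yloxy)-2-(trimethylsilyl)phenyl N,N-diethylcarbamate, racemic | CCN(CC)C(=O)Oc1c([Si](C)(C)C)c(OC2CCCCO2)cc(CCc2ccc(OCOC)cc2)c1 | intermediate
14 | prenyl bromide (1-bromo-3-methylbut-2-ene) | CC(C)=CCBr | starting material
15 | 6-lithio derivative of 13, lithium between the carbamate and the arylethyl chain (not isolated) | [Li]c1c(CCc2ccc(OCOC)cc2)cc(OC2CCCCO2)c([Si](C)(C)C)c1OC(=O)N(CC)CC | intermediate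
16 | arylcopper corresponding to 15 (not isolated) | [Cu]c1c(CCc2ccc(OCOC)cc2)cc(OC2CCCCO2)c([Si](C)(C)C)c1OC(=O)N(CC)CC | intermediate
17 | 3-[2-[4-(methoxymethoxy)phenyl]ethyl]-2-(3-methylbut-2-en-1-yl)-5-(tetrahydro-2H-pyran-2-yloxy)-6-(trimethylsilyl)phenyl N,N-diethylcarbamate, racemic | CC(C)=CCc1c(CCc2ccc(OCOC)cc2)cc(OC2CCCCO2)c([Si](C)(C)C)c1OC(=O)N(CC)CC | intermediate
18 | 3-hydroxy-5-[2-[4-(methoxymethoxy)phenyl]ethyl]-6-(3-methylbut-2-en-1-yl)-2-(trimethylsilyl)phenyl N,N-diethylcarbamate | CC(C)=CCc1c(CCc2ccc(OCOC)cc2)cc(O)c([Si](C)(C)C)c1OC(=O)N(CC)CC | intermediate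
19 | 3-[(diethylcarbamoyl)oxy]-5-[2-[4-(methoxymethoxy)phenyl]ethyl]-4-(3-methylbut-2-en-1-yl)-2-(trimethylsilyl)phenyl trifluoromethanesulfonate (key-step precursor) | CC(C)=CCc1c(CCc2ccc(OCOC)cc2)cc(OS(=O)(=O)C(F)(F)F)c([Si](C)(C)C)c1OC(=O)N(CC)CC | intermediate
20 | prenal (3-methylbut-2-enal) | CC(C)=CC=O | starting material
21 | aryne with the formal triple bond between C4a and C8a, carrying the C5 diethylcarbamate, C6 prenyl and C7 arylethyl groups (not isolated) | CC(C)=CCC1=C(OC(=O)N(CC)CC)C#CC=C1CCc1ccc(OCOC)cc1 | intermediate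
22 | 2H-benzoxete fused at C4a–C8a, with O on C8a and CH(CH=CMe2) on C4a, ring A otherwise as in 21; racemic at the oxetene carbon (not isolated) | CC(C)=CCc1c(CCc2ccc(OCOC)cc2)cc2c(c1OC(=O)N(CC)CC)C(C=C(C)C)O2 | intermediate
23 | (Z)-ortho-quinone methide: cyclohexa-2,4-dien-1-one with C8a as C=O and a 3-methylbut-2-en-1-ylidene group on C4a, the vinyl arm cis to the carbonyl (not isolated) | O=C1C=C(CCc2ccc(OCOC)cc2)C(CC=C(C)C)=C(OC(=O)N(CC)CC)/C1=C/C=C(C)C | intermediate
24 | 2,2-dimethyl-7-[2-[4-(methoxymethoxy)phenyl]ethyl]-6-(3-methylbut-2-en-1-yl)-2H-chromen-5-yl N,N-diethylcarbamate | CC(C)=CCc1c(CCc2ccc(OCOC)cc2)cc2c(c1OC(=O)N(CC)CC)C=CC(C)(C)O2 | intermediate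
25 | 7-[2-(4-hydroxyphenyl)ethyl]-2,2-dimethyl-6-(3-methylbut-2-en-1-yl)-2H-chromen-5-yl N,N-diethylcarbamate | CC(C)=CCc1c(CCc2ccc(O)cc2)cc2c(c1OC(=O)N(CC)CC)C=CC(C)(C)O2 | intermediate
26 | 7-[2-(4-hydroxyphenyl)ethyl]-2,2-dimethyl-6-(3-methylbut-2-en-1-yl)-2H-chromen-5-ol | CC(C)=CCc1c(CCc2ccc(O)cc2)cc2c(c1O)C=CC(C)(C)O2 | target

**Step count.** Total: 12 steps. Longest linear sequence: 12 steps from 1 (nine to the precursor 19, the key step, two after it).

**Steps most likely to fail**

1. Step 10. The aryne may be consumed by intermolecular ene or [2+2] reaction with the prenyl and chromene alkenes, the quinone methide may be trapped by a second aryne, or addition may occur in the reverse orientation. Fallback, from 11 back to 24: the aryllithium 12, made as in step 6, is added to prenal at −78 °C and quenched cold with AcOH to give the allylic benzylic alcohol F1. PPTS in MeOH followed by warming in toluene removes the acetal and dehydrates F1 through an ortho-quinone methide that can only use O1, because the C5 oxygen is still a carbamate. Oxa-6π closure then gives the 6-unsubstituted chromene carbamate F2. Carbamate-directed lithiation of F2 at C6 (s-BuLi, TMEDA, −78 °C), CuBr·SMe2 and prenyl bromide give 24, and the route resumes at step 11.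

2. Step 7. Metalation may occur at the wrong site (ortho to the ring B acetal ether), the carbamoyl group may migrate before transmetalation, or allylation may take place at the tertiary terminus. Fallback, from 11 back to 17, replacing steps 6 and 7: NBS in MeCN at 0 °C should brominate ring A para to the acetal oxygen (future C6) to give the aryl bromide F3. LDA with TMSCl present in THF at −78 °C silylates the carbon between the two oxygens without touching the bromide, giving the bromo silane F4. Linear-selective Negishi coupling of F4 with prenylzinc bromide (Pd(OAc)2, CPhos, THF, rt) gives 17, and the route resumes at step 8.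

3. Step 11. Under protic acid, methanol may add to the prenyl alkene or the chromene may degrade before the acetal is fully cleaved. Fallback, from 24 back to 25: TMSOTf and 2,2'-bipyridyl in MeCN at 0 °C exchange the methoxymethyl group for silicon without a Brønsted acid, giving the aryl trimethylsilyl ether F5. Stirring F5 with water hydrolyses the silyl ether to 25, and the route resumes at step 12.

**Further compounds**

F1 | step 10 | 2-(1-hydroxy-3-methylbut-2-en-1-yl)-5-[2-[4-(methoxymethoxy)phenyl]ethyl]-3-(tetrahydro-2H-pyran-2-yloxy)phenyl N,N-diethylcarbamate, mixture of racemic diastereomers | CCN(CC)C(=O)Oc1cc(CCc2ccc(OCOC)cc2)cc(OC2CCCCO2)c1C(O)C=C(C)C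
F2 | step 10 | 2,2-dimethyl-7-[2-[4-(methoxymethoxy)phenyl]ethyl]-2H-chromen-5-yl N,N-diethylcarbamate | CCN(CC)C(=O)Oc1cc(CCc2ccc(OCOC)cc2)cc2c1C=CC(C)(C)O2
F3 | step 7 | 2-bromo-3-[2-[4-(methoxymethoxy)phenyl]ethyl]-5-(tetrahydro-2H-pyran-2-yloxy)phenyl N,N-diethylcarbamate, racemic | CCN(CC)C(=O)Oc1cc(OC2CCCCO2)cc(CCc2ccc(OCOC)cc2)c1Br
F4 | step 7 | 2-bromo-3-[2-[4-(methoxymethoxy)phenyl]ethyl]-5-(tetrahydro-2H-pyran-2-yloxy)-6-(trimethylsilyl)phenyl N,N-diethylcarbamate, racemic | CCN(CC)C(=O)Oc1c([Si](C)(C)C)c(OC2CCCCO2)cc(CCc2ccc(OCOC)cc2)c1Br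
F5 | step 11 | 2,2-dimethyl-6-(3-methylbut-2-en-1-yl)-7-[2-[4-(trimethylsilyloxy)phenyl]ethyl]-2H-chromen-5-yl N,N-diethylcarbamate | CC(C)=CCc1c(CCc2ccc(O[Si](C)(C)C)cc2)cc2c(c1OC(=O)N(CC)CC)C=CC(C)(C)O2
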